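## Retrosynthetic overview

1. Target 16 ⇐ one-pot hydrogenation of both C=C bonds and hydrogenolysis of the three O-benzyl groups of bis-stilbene 15; the aryl methyl ether stays.
2. Each Ar–CH=CH–Ar' ⇐ Cu/quinoline decarboxylation of an (E)-2,3-diarylpropenoic acid made by Perkin–Oglialoro (aldol-type) condensation of ArCHO with Ar'CH2CO2H. The convergent C–D condensation 9 + 13 → 14 is the key C–C bond formation; the A–B bond (2 + 3 → 5) is made the same way.
3. Diaryl ether B–O–C ⇐ SNAr of phenol 7 on 4-fluorobenzaldehyde 8, which also delivers the aldehyde for the key step.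
4. Building blocks: 3,4-dihydroxybenzaldehyde (regioselective 4-O-benzylation), 3-methoxyphenylacetic acid, and 2',5'-dihydroxyacetophenone (benzylation, Willgerodt–Kindler, hydrolysis → arylacetic acid 13).
5. No ring is formed: all four benzene rings are bought and joined in the order A–B, then B–O–C, then C–D.

Assumption: the target has no stereocentre and no C=C bond, so there is no enantiomer to select; alkene geometries of intermediates are drawn as the expected major isomers and are erased in the last step.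

## Route

Step 1
Reactants: 1 3,4-dihydroxybenzaldehyde
Product: 2 4-(benzyloxy)-3-hydroxybenzaldehyde
Conditions: BnBr (1.05 eq), NaHCO3 (1.5 eq), NaI (0.1 eq), DMF, 40 °C, 20 h
Reagents that add atoms: benzyl bromide, BrCc1ccccc1
Why: Williamson etherification in which the weak base deprotonates only the more acidic 4-OH (para to CHO), giving regioselective mono-O-benzylation.

Step 2
Reactants: 2 4-(benzyloxy)-3-hydroxybenzaldehyde; 3 (3-methoxyphenyl)acetic acid
Product: 5 (E)-3-[3-acetoxy-4-(benzyloxy)phenyl]-2-(3-methoxyphenyl)prop-2-enoic acid, via O-acetyl aldehyde 4 (not isolated)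
Conditions: Ac2O (6 eq), Et3N (3 eq), 120 °C, 6 h; then ice/2 M HCl
Reagents that add atoms: acetic anhydride, CC(=O)OC(C)=O
Why: Perkin–Oglialoro condensation (Et3N-mediated aldol addition of the Ac2O-activated arylacetic acid to the aldehyde, then β-elimination) after in-situ acetylation of the phenol; the E acid with the two aryl groups cis is the thermodynamic product, and no stereocentre is created.

Step 3
Reactants: 5 (E)-3-[3-acetoxy-4-(benzyloxy)phenyl]-2-(3-methoxyphenyl)prop-2-enoic acid
Product: 6 (E)-3-[4-(benzyloxy)-3-hydroxyphenyl]-2-(3-methoxyphenyl)prop-2-enoic acid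
Conditions: 2 M aq NaOH (4 eq), THF, rt, 2 h; then 2 M HCl to pH 2
Reagents that add atoms: none
Why: Saponification of the aryl acetate is fast at room temperature and leaves the benzyl ether, methyl ether and acrylic acid untouched.

Step 4
Reactants: 6 (E)-3-[4-(benzyloxy)-3-hydroxyphenyl]-2-(3-methoxyphenyl)prop-2-enoic acid
Product: 7 2-(benzyloxy)-5-[(Z)-2-(3-methoxyphenyl)ethenyl]phenol
Conditions: Cu powder (0.5 eq), quinoline, 200 °C, 2 h, N2
Reagents that add atoms: none
Why: Copper/quinoline protodecarboxylation of an α-arylcinnamic acid replaces CO2H by H with retention, so the aryl groups stay cis (Z); this works on the free-phenol analogue in the combretastatin series.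

Step 5
Reactants: 7 2-(benzyloxy)-5-[(Z)-2-(3-methoxyphenyl)ethenyl]phenol; 8 4-fluorobenzaldehyde
Product: 9 4-{2-(benzyloxy)-5-[(Z)-2-(3-methoxyphenyl)ethenyl]phenoxy}benzaldehyde
Conditions: K2CO3 (2 eq), DMF, 120 °C, 12 h, N2
Reagents that add atoms: none
Why: SNAr (addition–elimination through a Meisenheimer complex) of the phenoxide on the para-formyl-activated aryl fluoride, the standard diaryl ether formation for bis(bibenzyl)s.

Step 6
Reactants: 10 1-(2,5-dihydroxyphenyl)ethan-1-one (2',5'-dihydroxyacetophenone)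
Product: 11 1-[2,5-bis(benzyloxy)phenyl]ethan-1-one
Conditions: BnBr (2.4 eq), K2CO3 (3 eq), DMF, 70 °C, 16 h, N2
Reagents that add atoms: benzyl bromide, BrCc1ccccc1
Why: Double Williamson etherification; warm K2CO3/DMF also alkylates the hydrogen-bonded 2-OH, and nitrogen protects the hydroquinone from air oxidation.

Step 7
Reactants: 11 1-[2,5-bis(benzyloxy)phenyl]ethan-1-one
Product: 12 2-[2,5-bis(benzyloxy)phenyl]-1-(morpholin-4-yl)ethane-1-thione
Conditions: S8 (2.5 eq S), morpholine (4 eq), 130 °C, 10 h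
Reagents that add atoms: sulfur, S1SSSSSSS1; morpholine, C1COCCN1
Why: Willgerodt–Kindler reaction (enamine formation, thiation and migration of the oxidised carbon to the chain end) turns ArCOCH3 into the arylthioacetomorpholide with water as the only co-product; benzyl ethers are inert to sulfur/amine at this temperature.

Step 8
Reactants: 12 2-[2,5-bis(benzyloxy)phenyl]-1-(morpholin-4-yl)ethane-1-thione
Product: 13 [2,5-bis(benzyloxy)phenyl]acetic acid
Conditions: KOH (10 eq), EtOH/H2O 4:1, reflux, 16 h; then 2 M HCl; recrystallise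
Reagents that add atoms: water (O), supplied as aqueous KOH ([K+].[OH-])
Why: Alkaline hydrolysis of the thioamide gives the carboxylate; benzyl aryl ethers are stable to hot alkali, and recrystallisation removes sulfur residues.

Step 9
Reactants: 9 4-{2-(benzyloxy)-5-[(Z)-2-(3-methoxyphenyl)ethenyl]phenoxy}benzaldehyde; 13 [2,5-bis(benzyloxy)phenyl]acetic acid
Product: 14 (E)-2-[2,5-bis(benzyloxy)phenyl]-3-(4-{2-(benzyloxy)-5-[(Z)-2-(3-methoxyphenyl)ethenyl]phenoxy}phenyl)prop-2-enoic acid
Conditions: 13 (1.2 eq), Ac2O (5 eq), Et3N (3 eq), 120 °C, 8 h; then H2O, 2 M HCl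
Reagents that add atoms: none
Why: Key convergent Perkin–Oglialoro condensation, an intermolecular aldol addition of the activated arylacetic acid to the aryl aldehyde followed by elimination; it forms the C–D carbon–carbon bond, gives the E acid, and creates no stereocentre.

Step 10
Reactants: 14 (E)-2-[2,5-bis(benzyloxy)phenyl]-3-(4-{2-(benzyloxy)-5-[(Z)-2-(3-methoxyphenyl)ethenyl]phenoxy}phenyl)prop-2-enoic acid
Product: 15 1,4-bis(benzyloxy)-2-[(Z)-2-(4-{2-(benzyloxy)-5-[(Z)-2-(3-methoxyphenyl)ethenyl]phenoxy}phenyl)ethenyl]benzene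
Conditions: Cu powder (0.5 eq), quinoline, 200 °C, 2 h, N2; acid wash, chromatography
Reagents that add atoms: none
Why: Copper/quinoline protodecarboxylation as in step 4; aryl benzyl ethers and the diaryl ether are thermally stable at 200 °C, and the alkene geometry is irrelevant for the next step.

Step 11
Reactants: 15 1,4-bis(benzyloxy)-2-[(Z)-2-(4-{2-(benzyloxy)-5-[(Z)-2-(3-methoxyphenyl)ethenyl]phenoxy}phenyl)ethenyl]benzene
Product: 16 2-[2-(4-{2-hydroxy-5-[2-(3-methoxyphenyl)ethyl]phenoxy}phenyl)ethyl]benzene-1,4-diol (target)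
Conditions: H2 (3 bar), 10% Pd/C, EtOAc/EtOH 1:1, rt, 16 h; work-up under N2
Reagents that add atoms: none
Why: Catalytic hydrogenation saturates both stilbene C=C bonds and hydrogenolyses the three benzyl aryl ethers in one operation, while the aryl methyl ether and diaryl ether are inert.

## Compound list

1 | 3,4-dihydroxybenzaldehyde | O=Cc1ccc(O)c(O)c1 | starting material
2 | 4-(benzyloxy)-3-hydroxybenzaldehyde | O=Cc1ccc(OCc2ccccc2)c(O)c1 | intermediate
3 | (3-methoxyphenyl)acetic acid | COc1cccc(CC(=O)O)c1 | starting material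
4 | 2-(benzyloxy)-5-formylphenyl acetate (O-acetyl aldehyde) | CC(=O)Oc1cc(C=O)ccc1OCc1ccccc1 | intermediate (not isolated)
5 | (E)-3-[3-acetoxy-4-(benzyloxy)phenyl]-2-(3-methoxyphenyl)prop-2-enoic acid | OC(=O)/C(c1cccc(OC)c1)=C/c1ccc(OCc2ccccc2)c(OC(C)=O)c1 | intermediate
6 | (E)-3-[4-(benzyloxy)-3-hydroxyphenyl]-2-(3-methoxyphenyl)prop-2-enoic acid | OC(=O)/C(c1cccc(OC)c1)=C/c1ccc(OCc2ccccc2)c(O)c1 | intermediate
7 | 2-(benzyloxy)-5-[(Z)-2-(3-methoxyphenyl)ethenyl]phenol | COc1cccc(/C=C\c2ccc(OCc3ccccc3)c(O)c2)c1 | intermediate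
8 | 4-fluorobenzaldehyde | O=Cc1ccc(F)cc1 | starting material
9 | 4-{2-(benzyloxy)-5-[(Z)-2-(3-methoxyphenyl)ethenyl]phenoxy}benzaldehyde | COc1cccc(/C=C\c2ccc(OCc3ccccc3)c(Oc3ccc(C=O)cc3)c2)c1 | intermediate
10 | 1-(2,5-dihydroxyphenyl)ethan-1-one | CC(=O)c1cc(O)ccc1O | starting material
11 | 1-[2,5-bis(benzyloxy)phenyl]ethan-1-one | CC(=O)c1cc(OCc2ccccc2)ccc1OCc1ccccc1 | intermediate
12 | 2-[2,5-bis(benzyloxy)phenyl]-1-(morpholin-4-yl)ethane-1-thione | S=C(Cc1cc(OCc2ccccc2)ccc1OCc1ccccc1)N1CCOCC1 | intermediate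
13 | [2,5-bis(benzyloxy)phenyl]acetic acid | OC(=O)Cc1cc(OCc2ccccc2)ccc1OCc1ccccc1 | intermediate
14 | (E)-2-[2,5-bis(benzyloxy)phenyl]-3-(4-{2-(benzyloxy)-5-[(Z)-2-(3-methoxyphenyl)ethenyl]phenoxy}phenyl)prop-2-enoic acid | OC(=O)/C(c1cc(OCc2ccccc2)ccc1OCc1ccccc1)=C/c1ccc(Oc2cc(/C=C\c3cccc(OC)c3)ccc2OCc2ccccc2)cc1 | intermediate
15 | 1,4-bis(benzyloxy)-2-[(Z)-2-(4-{2-(benzyloxy)-5-[(Z)-2-(3-methoxyphenyl)ethenyl]phenoxy}phenyl)ethenyl]benzene | COc1cccc(/C=C\c2ccc(OCc3ccccc3)c(Oc3ccc(/C=C\c4cc(OCc5ccccc5)ccc4OCc4ccccc4)cc3)c2)c1 | intermediate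
16 | 2-[2-(4-{2-hydroxy-5-[2-(3-methoxyphenyl)ethyl]phenoxy}phenyl)ethyl]benzene-1,4-diol | COc1cccc(CCc2ccc(O)c(Oc3ccc(CCc4cc(O)ccc4O)cc3)c2)c1 | target

## Step count and risks

Total steps: 11. Longest linear sequence: 8 (steps 1, 2, 3, 4, 5, 9, 10, 11); the side branch to acid 13 is steps 6–8.

Risk 1, step 7 (Willgerodt–Kindler on an ortho-benzyloxy ketone, which can be sluggish and tarry). The fallback sets out from 11 and comes back at 13. Ketone 11 is treated with PhI(OAc)2 and catalytic H2SO4 in trimethyl orthoformate/MeOH at 60 °C, an oxidative 1,2-aryl shift that gives methyl [2,5-bis(benzyloxy)phenyl]acetate F1. Saponification with LiOH in THF/H2O and acidification then gives 13. This replaces the sulfur chemistry by a hypervalent-iodine rearrangement and also removes the sulfur-carry-over problem.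

Risk 2, step 10 (200 °C Cu/quinoline decarboxylation on the fully elaborated acid 14; step 4 has the same hazard with better precedent). The fallback sets out from 9 together with 13 and comes back at 15, by-passing steps 9 and 10 while keeping an aldol as the bond-forming event. Acid 13 is converted to its dianion with LDA (2.2 eq, THF, −78 to 0 °C) and added to aldehyde 9 at −78 °C (Ivanov aldol addition). This gives 2-[2,5-bis(benzyloxy)phenyl]-3-hydroxy-3-(4-{2-(benzyloxy)-5-[(Z)-2-(3-methoxyphenyl)ethenyl]phenoxy}phenyl)propanoic acid F2 as a racemic diastereomer mixture. Heating F2 with DMF dimethyl acetal in CHCl3 at 60 °C brings about decarboxylative dehydration under near-neutral conditions. The product is 15, accompanied by its isomer with an (E)-configured new alkene, 1,4-bis(benzyloxy)-2-[(E)-2-(4-{2-(benzyloxy)-5-[(Z)-2-(3-methoxyphenyl)ethenyl]phenoxy}phenyl)ethenyl]benzene F3. Both are taken through step 11 to 16.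

Risk 3, step 11 (five reductive events in one pot; traces of sulfur from the branch or of quinoline can poison Pd, and the hydroquinone product is air-sensitive). The fallback sets out from 15 and comes back at 16. Both alkenes are first saturated with diimide (TsNHNH2, NaOAc, DME/H2O, reflux), which needs no metal and leaves benzyl ethers alone. This gives 1,4-bis(benzyloxy)-2-[2-(4-{2-(benzyloxy)-5-[2-(3-methoxyphenyl)ethyl]phenoxy}phenyl)ethyl]benzene F4. The three benzyl ethers are then cleaved with BCl3 and pentamethylbenzene as cation scavenger in CH2Cl2 at −78 °C, conditions that do not touch the aryl methyl ether, to give 16.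

## Further compounds

F1 | step 7 | methyl [2,5-bis(benzyloxy)phenyl]acetate | COC(=O)Cc1cc(OCc2ccccc2)ccc1OCc1ccccc1
F2 | step 10 | 2-[2,5-bis(benzyloxy)phenyl]-3-hydroxy-3-(4-{2-(benzyloxy)-5-[(Z)-2-(3-methoxyphenyl)ethenyl]phenoxy}phenyl)propanoic acid (racemic diastereomer mixture) | OC(=O)C(c1cc(OCc2ccccc2)ccc1OCc1ccccc1)C(O)c1ccc(Oc2cc(/C=C\c3cccc(OC)c3)ccc2OCc2ccccc2)cc1
F3 | step 10 | 1,4-bis(benzyloxy)-2-[(E)-2-(4-{2-(benzyloxy)-5-[(Z)-2-(3-methoxyphenyl)ethenyl]phenoxy}phenyl)ethenyl]benzene | COc1cccc(/C=C\c2ccc(OCc3ccccc3)c(Oc3ccc(/C=C/c4cc(OCc5ccccc5)ccc4OCc4ccccc4)cc3)c2)c1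
F4 | step 11 | 1,4-bis(benzyloxy)-2-[2-(4-{2-(benzyloxy)-5-[2-(3-methoxyphenyl)ethyl]phenoxy}phenyl)ethyl]benzene | COc1cccc(CCc2ccc(OCc3ccccc3)c(Oc3ccc(CCc4cc(OCc5ccccc5)ccc4OCc4ccccc4)cc3)c2)c1
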